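## Retrosynthetic overview

1. Numbering: ring C1 (bearing exocyclic C12H2), C2, C3, C4=C5 (C5 bearing carboxyl C13), C6, C7 (isovaleryloxy), C8, C9 (Me2), C10, C11 (OH). The route rests on one feature: C7–C8–C9(Me2)–C10–C11 together with C1 are the six carbons of dimedone. One extra C1–C7 bond turns the eleven-membered ring into a cyclohexane (C1, C7–C11) fused to a cycloheptene (C1–C7), and O–C7, C1 and C12–O then stand in the 1,3-relationship that allows this bond to be broken again with formation of C1=C12.
2. Endgame: C11–OH from its silyl ether; the C13 acid from an allylic PMB ether; the C7 isovalerate from a C7 ketone by reagent-controlled reduction.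
3. Key disconnection: the eleven-membered β,γ-unsaturated C7 ketone with C1=C12 from a bicyclo[5.4.0]undecene (C4=C5) carrying C7–OH and C12–OTs, by fragmentation of the C1–C7 bond.
4. Bicycle from ring-closing metathesis (C4=C5) of a cyclohexanol with a butenyl chain on C1 and a 2-(alkoxymethyl)allyl chain on C7; C7 chain by zinc allylation; C11 by CBS desymmetrization of 2-butenyl-2-acetoxymethyl-dimedone; this from dimedone, acrolein and formaldehyde; the allyl bromide from 2-methylenepropane-1,3-diol.
5. Ring order: six-membered ring bought as dimedone; seven-membered ring by metathesis (step 10); eleven-membered ring by fragmentation (step 13).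

Key step: step 13

Remark: C1 (from step 5) and C7 (from step 9) are stereogenic only until step 13, where both become trigonal; steps 5 and 9 may give epimers at these carbons, which are carried on unseparated, and names and SMILES show one representative isomer (O11, C12 and O7 on one face of the six-membered ring, the two alkenyl chains on the other).

## Route

Step 1
Reactants: 1 dimedone; 2 acrolein
Product: 3 2-hydroxy-7,7-dimethyl-2,3,4,6,7,8-hexahydro-5H-chromen-5-one (racemic lactol)
Conditions: acrolein (1.2 equiv), H2O, rt
Reagents that add atoms: none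
Why: Michael addition of the acidic 1,3-dione to acrolein needs no added base in water, and the adduct is trapped as the cyclic enol hemiacetal, which blocks a second addition and whose racemic hemiacetal carbon is removed in step 2.

Step 2
Reactants: 3 lactol
Product: 5 2-(but-3-en-1-yl)-5,5-dimethylcyclohexane-1,3-dione, via enolate aldehyde 4 (not isolated)
Conditions: Ph3PCH3Br (2.2 equiv), KOtBu (3.2 equiv), THF, 0 °C to rt; then 1 M HCl
Reagents that add atoms: methyltriphenylphosphonium bromide, C[P+](c1ccccc1)(c1ccccc1)c1ccccc1.[Br-]
Why: Wittig methylenation of a lactol, in which base opens the hemiacetal to the dione enolate 4 so that the diketone is masked as its enolate while the free aldehyde is olefinated, and acid work-up returns the 2-alkyl dione.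

Step 3
Reactants: 5 2-(but-3-en-1-yl)-5,5-dimethylcyclohexane-1,3-dione; 6 formaldehyde
Product: 7 2-(but-3-en-1-yl)-2-(hydroxymethyl)-5,5-dimethylcyclohexane-1,3-dione
Conditions: 37% aq. CH2O (excess), NaHCO3 (cat.), THF/H2O, rt
Reagents that add atoms: none
Why: Aldol addition (hydroxymethylation) of the 2-alkyl-1,3-dione enolate to formaldehyde, a known reaction of 2-alkyl cyclic 1,3-diones, builds quaternary C1 with C12 and creates no stereocentre because the two carbonyl arms remain equivalent.

Step 4
Reactants: 7 hydroxymethyl dione
Product: 8 [1-(but-3-en-1-yl)-4,4-dimethyl-2,6-dioxocyclohexyl]methyl acetate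
Conditions: Ac2O, pyridine, 4-(dimethylamino)pyridine (cat.), CH2Cl2, 0 °C
Reagents that add atoms: acetic anhydride, CC(=O)OC(C)=O
Why: Fast acylation of the primary hydroxyl removes the free β-hydroxy group, so that retro-aldol loss of formaldehyde is no longer possible, and the acetate is orthogonal to the silyl and PMB ethers used later.

Step 5
Reactants: 8 acetoxymethyl dione
Product: 10 (11S) hydroxy ketone [(2S)-1-(but-3-en-1-yl)-2-hydroxy-4,4-dimethyl-6-oxocyclohexyl]methyl acetate (drawn epimer 1S), via catechol borate 9 (not isolated)
Conditions: (R)-1-methyl-3,3-diphenyltetrahydro-1H,3H-pyrrolo[1,2-c][1,3,2]oxazaborole (0.2 equiv), catecholborane (1.1 equiv), PhNEt2, toluene, −78 to −40 °C; MeOH quench, aq. NaHCO3 work-up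
Reagents that add atoms: none
Why: Corey–Bakshi–Shibata reduction used as a desymmetrization of the prochiral 2,2-disubstituted 1,3-dione: with quaternary C1 as the large and C10H2 as the small flank the (R)-catalyst should deliver hydride so that whichever carbonyl reacts gives the (11S) carbinol, catecholborane at low temperature spares the terminal alkene and the acetate and stops after one carbonyl, and C1 becomes stereogenic only through the choice of carbonyl (both epimers are 11S).

Step 6
Reactants: 10 hydroxy ketone
Product: 11 (11S) silyl ether, [1-(but-3-en-1-yl)-2-(tert-butyldimethylsilyloxy)-4,4-dimethyl-6-oxocyclohexyl]methyl acetate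
Conditions: TBSOTf, 2,6-lutidine, CH2Cl2, −78 to 0 °C
Reagents that add atoms: tert-butyldimethylsilyl triflate, CC(C)(C)[Si](C)(C)OS(=O)(=O)C(F)(F)F
Why: Silylation with the silyl triflate and a non-nucleophilic base protects the hindered secondary hydroxyl without retro-aldol cleavage of the β-hydroxy ketone and leaves C11 unchanged.

Step 7
Reactants: 12 2-methylenepropane-1,3-diol
Product: 13 2-[(4-methoxybenzyloxy)methyl]prop-2-en-1-ol
Conditions: NaH (1.0 equiv), PMBCl, Bu4NI (cat.), THF/DMF, 0 °C to rt, diol in excess
Reagents that add atoms: 4-methoxybenzyl chloride, COc1ccc(CCl)cc1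
Why: Williamson etherification of a symmetric diol, where an excess of diol and one equivalent of base favour the mono-ether.

Step 8
Reactants: 13 mono-PMB ether
Product: 14 1-{[2-(bromomethyl)allyloxy]methyl}-4-methoxybenzene
Conditions: CBr4, PPh3, CH2Cl2, 0 °C
Reagents that add atoms: carbon tetrabromide, BrC(Br)(Br)Br
Why: Appel bromination converts the primary allylic alcohol into the bromide under neutral conditions that leave the PMB ether intact.

Step 9
Reactants: 11 silyloxy ketone; 14 allyl bromide
Product: 16 C7 tertiary homoallylic alcohol (diene), via allylzinc bromide 15 (not isolated)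
Conditions: activated Zn dust, THF, 0 °C to rt (bromide added to Zn and ketone); sat. aq. NH4Cl
Reagents that add atoms: none
Why: Barbier-type allylation, in which allylzinc bromide 15 adds through a cyclic six-membered transition state even to the hindered C7 ketone and tolerates the acetate, silyl and PMB groups; the face of attack (drawn anti to the C11 silyloxy group) fixes C7 only until step 13.

Step 10
Reactants: 16 diene
Product: 17 bicyclo[5.4.0]undecene acetate (C4=C5 in the seven-membered ring, C7–OH, C12–OAc, C11–OTBS, C13–OPMB)
Conditions: second-generation Grubbs catalyst RuCl2(=CHPh)(H2IMes)(PCy3) (5 mol %), CH2Cl2 (5 mM), 40 °C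
Reagents that add atoms: none
Why: Ring-closing olefin metathesis between the monosubstituted butenyl alkene and the 1,1-disubstituted allyl alkene gives the trisubstituted cycloheptene with loss of ethylene, and in a seven-membered ring only the ring-cis C4=C5 geometry (C3 and C6 cis, the 4E descriptor of the target) can form.

Step 11
Reactants: 17 bicyclic acetate
Product: 18 bicyclic 1,3-diol (C7–OH tertiary, C12–OH primary)
Conditions: K2CO3, MeOH, rt
Reagents that add atoms: none
Why: Base-catalysed transesterification with methanol removes the primary acetate as methyl acetate while the silyl ether, the PMB ether and the alkene are inert.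

Step 12
Reactants: 18 bicyclic diol
Product: 19 bicyclic hydroxy tosylate (C7–OH, C12–OTs, C11–OTBS, C13–OPMB)
Conditions: TsCl, Et3N, 4-(dimethylamino)pyridine (cat.), CH2Cl2, 0 °C to rt
Reagents that add atoms: p-toluenesulfonyl chloride, Cc1ccc(S(Cl)(=O)=O)cc1
Why: Sulfonylation distinguishes the primary C12 hydroxyl from the tertiary C7 hydroxyl on steric grounds and uses only an amine base, so the 1,3-diol monotosylate should form without premature fragmentation.

Step 13
Reactants: 19 bicyclic hydroxy tosylate
Product: 21 eleven-membered C7 ketone (C1=C12, 4E, 11S), via potassium alkoxide 20 (not isolated)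
Conditions: KOtBu (1.05 equiv), THF, −20 to 0 °C; pH 7 phosphate buffer quench
Reagents that add atoms: none
Why: Heterolytic (Grob-type) fragmentation of a 1,3-diol monosulfonate, the known way to open a fused bicycle to a medium-ring unsaturated ketone: KOtBu forms the tertiary C7 alkoxide 20, whose oxygen lone pair pushes into C7 as the C1–C7 ring-fusion bond breaks and its electrons expel tosylate from C12, so that C7=O and C1=C12 form in one concerted step. No ring is closed; cleavage of the bond shared by the six- and seven-membered rings merges them into the eleven-membered ring. No stereocentre is created: C1 and C7 become trigonal, so all C1/C7 epimers give the same product, C11 (S) is untouched and the C4=C5 geometry fixed in the cycloheptene is carried over as the ring-cis (4E) alkene. The required anti-periplanar arrangement of C1–C7 and C12–O is always reachable because C12 is exocyclic and rotates freely, which together with the neopentyl character of C12 should let fragmentation outrun 4-exo-tet oxetane closure. The C11 oxygen is capped as a bulky TBS ether so that it cannot act as a second electrofugal alkoxide, and one equivalent of base at low temperature, used up as potassium tosylate forms, leaves nothing to move the β,γ-alkene of the product into conjugation with the new ketone.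

Step 14
Reactants: 21 eleven-membered ketone
Product: 22 (4E,7S,11S) C7 alcohol
Conditions: NADPH-dependent ketoreductase ((7S)-selective, chosen from a commercial screening panel), NADP+ (cat.), i-PrOH, phosphate buffer pH 7/DMSO, 30 °C
Reagents that add atoms: none
Why: Enzymatic ketone reduction under reagent control sets C7 as (S), a choice made because the two CH2 flanks of C7 are too alike for substrate or small-catalyst control; the neutral buffer keeps the β,γ-alkene in place and any (11R) material from step 5 would become a separable diastereomer.

Step 15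
Reactants: 22 C7 alcohol
Product: 23 (7S) isovalerate (C11–OTBS, C13–OPMB)
Conditions: isovaleryl chloride, pyridine, 4-(dimethylamino)pyridine (cat.), CH2Cl2, 0 °C to rt
Reagents that add atoms: isovaleryl chloride, CC(C)CC(Cl)=O
Why: Nucleophile-catalysed acylation of the secondary alcohol proceeds with retention at C7 and does not touch the silyl or PMB ether.

Step 16
Reactants: 23 isovalerate PMB ether
Product: 24 primary allylic alcohol at C13
Conditions: DDQ, CH2Cl2/pH 7 buffer, 0 °C
Reagents that add atoms: none
Why: Oxidative cleavage of the p-methoxybenzyl ether by DDQ (benzylic hydride abstraction, then hydrolysis of the oxocarbenium ion) in buffered wet CH2Cl2 leaves the silyl ether, the ester and both alkenes alone.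

Step 17
Reactants: 24 allylic alcohol
Product: 25 enal (C13 aldehyde)
Conditions: MnO2, CH2Cl2, rt
Reagents that add atoms: none
Why: MnO2 oxidation is selective for the primary allylic alcohol, C11 cannot compete because it is silylated, and the (4E) geometry, the stable one for a 2-substituted enal, is kept.

Step 18
Reactants: 25 enal
Product: 26 C13 carboxylic acid (C11–OTBS)
Conditions: NaClO2, NaH2PO4, 2-methyl-2-butene, t-BuOH/H2O, 0 °C to rt
Reagents that add atoms: sodium chlorite, [Na+].[O-]Cl=O
Why: Pinnick oxidation converts the enal into the acid without touching the alkenes, since 2-methyl-2-butene traps the hypochlorous acid formed.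

Step 19
Reactants: 26 silyl-protected acid
Product: 27 target CNP0400752.1, (4E,7S,11S)
Conditions: HF·pyridine, pyridine, THF, 0 °C to rt
Reagents that add atoms: none
Why: Desilylation with buffered HF·pyridine frees the C11 alcohol under weakly acidic conditions, so neither transannular acyl migration nor cleavage of the isovalerate (risks of basic fluoride) should occur.

## Compound list

1 | dimedone (5,5-dimethylcyclohexane-1,3-dione) | CC1(C)CC(=O)CC(=O)C1 | starting material
2 | acrolein | C=CC=O | starting material
3 | 2-hydroxy-7,7-dimethyl-2,3,4,6,7,8-hexahydro-5H-chromen-5-one (racemic) | CC1(C)CC(=O)C2=C(C1)OC(O)CC2 | intermediate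
4 | potassium enolate of 3-(4,4-dimethyl-2,6-dioxocyclohexyl)propanal (not isolated) | CC1(C)CC(=O)C(CCC=O)=C([O-])C1.[K+] | intermediate
5 | 2-(but-3-en-1-yl)-5,5-dimethylcyclohexane-1,3-dione | C=CCCC1C(=O)CC(C)(C)CC1=O | intermediate
6 | formaldehyde | C=O | starting material
7 | 2-(but-3-en-1-yl)-2-(hydroxymethyl)-5,5-dimethylcyclohexane-1,3-dione | C=CCCC1(CO)C(=O)CC(C)(C)CC1=O | intermediate
8 | [1-(but-3-en-1-yl)-4,4-dimethyl-2,6-dioxocyclohexyl]methyl acetate | C=CCCC1(COC(C)=O)C(=O)CC(C)(C)CC1=O | intermediate
9 | catechol borate of hydroxy ketone 10 (not isolated) | CC1(C)C[C@H](OB2Oc3ccccc3O2)[C@@](COC(C)=O)(CCC=C)C(=O)C1 | intermediate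
10 | [(1S,2S)-1-(but-3-en-1-yl)-2-hydroxy-4,4-dimethyl-6-oxocyclohexyl]methyl acetate (11S; O11 cis to C12) | CC1(C)C[C@H](O)[C@@](COC(C)=O)(CCC=C)C(=O)C1 | intermediate
11 | TBS ether of 10 (11S) | CC1(C)C[C@H](O[Si](C)(C)C(C)(C)C)[C@@](COC(C)=O)(CCC=C)C(=O)C1 | intermediate
12 | 2-methylenepropane-1,3-diol | C=C(CO)CO | starting material
13 | 2-[(4-methoxybenzyloxy)methyl]prop-2-en-1-ol | C=C(CO)COCc1ccc(OC)cc1 | intermediate
14 | 1-{[2-(bromomethyl)allyloxy]methyl}-4-methoxybenzene | C=C(CBr)COCc1ccc(OC)cc1 | intermediate
15 | {2-[(4-methoxybenzyloxy)methyl]allyl}zinc bromide (not isolated) | C=C(C[Zn]Br)COCc1ccc(OC)cc1 | intermediate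
16 | cyclohexanol with C1 butenyl and CH2OAc, C7 OH and 2-(PMBOCH2)allyl, C11 OTBS (11S; O11, C12, O7 cis) | CC1(C)C[C@H](O[Si](C)(C)C(C)(C)C)[C@@](COC(C)=O)(CCC=C)[C@@](O)(CC(=C)COCc2ccc(OC)cc2)C1 | intermediate
17 | cis-fused bicyclo[5.4.0]undecene, C4=C5, C7–OH, C12–OAc, C11–OTBS, C13–OPMB | CC1(C)C[C@H](O[Si](C)(C)C(C)(C)C)[C@@]2(COC(C)=O)CCC=C(COCc3ccc(OC)cc3)C[C@@]2(O)C1 | intermediate
18 | bicyclic diol, C7–OH and C12–OH | CC1(C)C[C@H](O[Si](C)(C)C(C)(C)C)[C@@]2(CO)CCC=C(COCc3ccc(OC)cc3)C[C@@]2(O)C1 | intermediate
19 | bicyclic hydroxy tosylate, C7–OH and C12–OTs (key precursor) | CC1(C)C[C@H](O[Si](C)(C)C(C)(C)C)[C@@]2(COS(=O)(=O)c3ccc(C)cc3)CCC=C(COCc4ccc(OC)cc4)C[C@@]2(O)C1 | intermediate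
20 | potassium C7 alkoxide of 19 (not isolated) | CC1(C)C[C@H](O[Si](C)(C)C(C)(C)C)[C@@]2(COS(=O)(=O)c3ccc(C)cc3)CCC=C(COCc4ccc(OC)cc4)C[C@@]2([O-])C1.[K+] | intermediate
21 | eleven-membered C7 ketone, C1=C12, (4E), (11S)-OTBS, C13–OPMB | C=C1CC/C=C(/COCc2ccc(OC)cc2)CC(=O)CC(C)(C)C[C@@H]1O[Si](C)(C)C(C)(C)C | intermediate
22 | (4E,7S,11S) C7 alcohol | C=C1CC/C=C(/COCc2ccc(OC)cc2)C[C@@H](O)CC(C)(C)C[C@@H]1O[Si](C)(C)C(C)(C)C | intermediate
23 | (4E,7S,11S) C7 isovalerate, C11–OTBS, C13–OPMB | C=C1CC/C=C(/COCc2ccc(OC)cc2)C[C@@H](OC(=O)CC(C)C)CC(C)(C)C[C@@H]1O[Si](C)(C)C(C)(C)C | intermediate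
24 | C13 allylic alcohol | C=C1CC/C=C(/CO)C[C@@H](OC(=O)CC(C)C)CC(C)(C)C[C@@H]1O[Si](C)(C)C(C)(C)C | intermediate
25 | C13 enal | C=C1CC/C=C(/C=O)C[C@@H](OC(=O)CC(C)C)CC(C)(C)C[C@@H]1O[Si](C)(C)C(C)(C)C | intermediate
26 | C13 acid, C11–OTBS | C=C1CC/C=C(/C(=O)O)C[C@@H](OC(=O)CC(C)C)CC(C)(C)C[C@@H]1O[Si](C)(C)C(C)(C)C | intermediate
27 | CNP0400752.1, (4E,7S,11S) hydroxy acid isovalerate | C=C1CC/C=C(/C(=O)O)C[C@@H](OC(=O)CC(C)C)CC(C)(C)C[C@@H]1O | target

## Step count and risks

Total step count: 19. Longest linear sequence: 17 steps (steps 1–6 and 9–19, from dimedone); steps 7–8 prepare the allyl bromide.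

Steps most likely to fail:

1. Step 13 (fragmentation). The alkoxide may react otherwise than by C1–C7 cleavage. It may close to the oxetane at C12. The silyl group may move from O11 to O7, which would expose a C11 alkoxide able to break the C1–C11 bond instead. The product may be deprotonated at C6, shifting C4=C5 into conjugation with the ketone. The fallback changes the activation from alkoxide push on an isolated tosylate to leaving-group pull without any alkoxide. It sets out from diol 18, which is treated with Tf2O and 2,6-lutidine in CH2Cl2 at −78 °C to give the primary C12 triflate F1, not isolated. On warming to 0 °C the neutral C7 hydroxyl should drive the same cleavage, with the proton taken by lutidine. The fallback comes back to the route at ketone 21.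

2. Step 14 (C7 reduction). No enzyme of the panel may accept the bulky, lipophilic substrate, or the facial selectivity at C7 may be insufficient. The fallback replaces stereoselective reduction by a stereoconvergent pair of esterifications. It sets out from ketone 21, which is reduced with NaBH4 in MeOH at −40 °C to both C7 epimers, separable as diastereomers. The (7S) epimer is compound 22 and continues with step 15. The (7R) alcohol F2 is esterified with inversion under Mitsunobu conditions (isovaleric acid, PPh3, diisopropyl azodicarboxylate, toluene, 0 °C to rt) to give ester 23 directly. The fallback comes back at 22 and at 23.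

3. Step 5 (desymmetrization). Enantioface discrimination may be too low, the second carbonyl may be reduced, or the borane may add to the terminal alkene. The fallback replaces borane delivery by metal–ligand bifunctional transfer hydrogenation, which avoids the borane side reactions and relies on a different recognition model. It sets out from dione 8, which is treated with RuCl(p-cymene)[TsNCH(Ph)CH(Ph)NH2] (the ligand antipode that gives 11S) and HCO2H/Et3N at rt. It comes back at hydroxy ketone 10 and makes no further compound (F0).

Further compounds

F1 | step 13 | C12 triflate of diol 18 (C7–OH, C12–OTf, C11–OTBS, C13–OPMB; not isolated) | CC1(C)C[C@H](O[Si](C)(C)C(C)(C)C)[C@@]2(COS(=O)(=O)C(F)(F)F)CCC=C(COCc3ccc(OC)cc3)C[C@@]2(O)C1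
F2 | step 14 | (4E,7R,11S) C7 alcohol, C7 epimer of 22 | C=C1CC/C=C(/COCc2ccc(OC)cc2)C[C@H](O)CC(C)(C)C[C@@H]1O[Si](C)(C)C(C)(C)C
F0 | step 5 | none | none
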